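## Retrosynthetic overview

1. The target comes from a trans-vinyl epoxide (C1'–C2') by palladium/borate methanolysis with net retention; the 5',6'-diacetate comes from a C5' ketone (CBS reduction, acetylation).
2. The dihydropyranone comes from ring-closing metathesis of a C6 acrylate/allyl pair; the oxirane from Sharpless epoxidation of an (S)-dienyl carbinol; the C6–C5 bond from catalytic asymmetric allylation of a dienal.
3. The whole C6–C7' keto-dienal comes from furan and an O-acetyl-D-lactate-derived diazoketone by rhodium-carbenoid ring-opening of the furan; the furan oxygen ends up as the lactone ring oxygen.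
4. Ring order: furan opened (step 2), oxirane closed (step 4), lactone closed (step 6), oxirane opened (step 9).

Assumption: (R)-2-acetoxypropanoyl chloride (O-acetyl-D-lactoyl chloride) is bought as such; side-chain carbons are called C1'–C7' counting outward from lactone carbon C6.

## Route

Step 1
Reactants: 1 (R)-2-acetoxypropanoyl chloride; 2 (trimethylsilyl)diazomethane
Product: 3 (2R)-4-diazo-3-oxobutan-2-yl acetate
Conditions: TMSCHN2 (2.0 equiv), THF/MeCN 1:1, 0 °C to rt; concentrate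
Reagents that add atoms: (trimethylsilyl)diazomethane, C[Si](C)(C)C=[N+]=[N-]
Why: C-acylation of the diazoalkane followed by loss of Me3SiCl (Arndt–Eistert-type diazoketone synthesis) needs no amine base, so the lactate stereocentre (future C6', R) is carried through unchanged.

Step 2
Reactants: 3 (2R)-4-diazo-3-oxobutan-2-yl acetate; 4 furan
Product: 6 (2R,4E,6E)-3,8-dioxoocta-4,6-dien-2-yl acetate, via 6Z-dienal isomer 5 (not isolated)
Conditions: Rh2(OAc)4 (1 mol%), furan (10 equiv), CH2Cl2, rt, slow addition of 3; then concentrate, I2 (2 mol%), CH2Cl2, rt, dark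
Reagents that add atoms: furan, c1ccoc1
Why: The electrophilic rhodium carbenoid adds at C2/C3 of furan and the adduct collapses by C–O cleavage (carbenoid furan ring-opening, "furan unravelling"), so the furan oxygen becomes the aldehyde oxygen and the ring C3–C4 bond emerges as the cis enal of 5, which catalytic iodine equilibrates to the all-trans dienal; no stereocentre is formed and C6' is untouched.

Step 3
Reactants: 6 (2R,4E,6E)-3,8-dioxoocta-4,6-dien-2-yl acetate; 7 allyltributylstannane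
Product: 9 (2R,4E,6E,8S)-8-hydroxy-3-oxoundeca-4,6,10-trien-2-yl acetate, via tributylstannyl ether 8 (not isolated)
Conditions: (S)-BINOL (20 mol%), Ti(OiPr)4 (10 mol%), 4 Å MS, CH2Cl2, −20 °C, 48 h; aq. NaHCO3
Reagents that add atoms: allyltributylstannane, C=CC[Sn](CCCC)(CCCC)CCCC
Why: In this Keck asymmetric allylation the chiral titanium Lewis acid activates only the aldehyde (ketone and acetate do not react with the allylstannane) and directs allyl to its Si face, setting C6 as S.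

Step 4
Reactants: 9 (2R,4E,6E,8S)-8-hydroxy-3-oxoundeca-4,6,10-trien-2-yl acetate; 10 tert-butyl hydroperoxide
Product: 11 (2R,4E)-5-{(2S,3S)-3-[(1S)-1-hydroxybut-3-en-1-yl]oxiran-2-yl}-3-oxopent-4-en-2-yl acetate
Conditions: Ti(OiPr)4 (20 mol%), L-(+)-DIPT (24 mol%), t-BuOOH (1.2 equiv, decane), 4 Å MS, CH2Cl2, −20 °C
Reagents that add atoms: tert-butyl hydroperoxide, CC(C)(C)OO
Why: Sharpless asymmetric epoxidation in the matched pairing (S-carbinol with L-(+)-tartrate, the fast-reacting case of the kinetic resolution) delivers oxygen only to the hydroxyl-bearing allylic C1'=C2' bond and anti (erythro) to the carbinol, setting C1' (S) and C2' (S), while the enone and terminal alkenes are not directed and the minor diastereomer from step 3 reacts too slowly to follow.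

Step 5
Reactants: 11 (2R,4E)-5-{(2S,3S)-3-[(1S)-1-hydroxybut-3-en-1-yl]oxiran-2-yl}-3-oxopent-4-en-2-yl acetate; 12 acryloyl chloride
Product: 13 (1S)-1-{(2S,3S)-3-[(1E,4R)-4-acetoxy-3-oxopent-1-en-1-yl]oxiran-2-yl}but-3-en-1-yl prop-2-enoate
Conditions: acryloyl chloride (1.5 equiv), i-Pr2NEt (2 equiv), CH2Cl2, −20 to 0 °C
Reagents that add atoms: acryloyl chloride, C=CC(=O)Cl
Why: Plain O-acylation of the only free hydroxyl (C6–OH) with an acid chloride and a hindered amine base, with C1'–O still locked in the oxirane and no stereocentre touched.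

Step 6
Reactants: 13 (1S)-1-{(2S,3S)-3-[(1E,4R)-4-acetoxy-3-oxopent-1-en-1-yl]oxiran-2-yl}but-3-en-1-yl prop-2-enoate
Product: 14 (2R,4E)-3-oxo-5-{(2S,3S)-3-[(2S)-6-oxo-3,6-dihydro-2H-pyran-2-yl]oxiran-2-yl}pent-4-en-2-yl acetate
Conditions: second-generation Grubbs catalyst RuCl2(=CHPh)(PCy3)(H2IMes) (5 mol%), CH2Cl2 (5 mM), 40 °C
Reagents that add atoms: none
Why: Ring-closing metathesis of the terminal allyl alkene onto the acrylate closes the six-membered α,β-unsaturated lactone with loss of ethene, the internal electron-poor enone alkene and the oxirane being inert to the ruthenium carbene.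

Step 7
Reactants: 14 (2R,4E)-3-oxo-5-{(2S,3S)-3-[(2S)-6-oxo-3,6-dihydro-2H-pyran-2-yl]oxiran-2-yl}pent-4-en-2-yl acetate; 15 catecholborane
Product: 17 (2R,3R,4E)-3-hydroxy-5-{(2S,3S)-3-[(2S)-6-oxo-3,6-dihydro-2H-pyran-2-yl]oxiran-2-yl}pent-4-en-2-yl acetate, via catecholborate ester 16 (not isolated)
Conditions: (R)-2-methyl-CBS-oxazaborolidine (0.2 equiv), catecholborane (1.5 equiv), toluene, −78 °C; pH 7 buffer
Reagents that add atoms: none
Why: In this Corey–Bakshi–Shibata reduction the (R)-oxazaborolidine treats the alkenyl arm as the large group and gives the 5'R carbinol, which is also the Felkin–Anh product (syn to the 6'-acetoxy group), so catalyst and substrate control are matched, and the conjugated lactone, oxirane and acetate are not reduced at −78 °C.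

Step 8
Reactants: 17 (2R,3R,4E)-3-hydroxy-5-{(2S,3S)-3-[(2S)-6-oxo-3,6-dihydro-2H-pyran-2-yl]oxiran-2-yl}pent-4-en-2-yl acetate; 18 acetic anhydride
Product: 19 (2R,3R,4E)-5-{(2S,3S)-3-[(2S)-6-oxo-3,6-dihydro-2H-pyran-2-yl]oxiran-2-yl}pent-4-ene-2,3-diyl diacetate
Conditions: Ac2O (2 equiv), pyridine, DMAP (cat.), CH2Cl2, 0 °C
Reagents that add atoms: acetic anhydride, CC(=O)OC(C)=O
Why: DMAP-catalysed acetylation of the single free hydroxyl completes the 5',6'-diacetate while C1'–O is still masked as the oxirane, which is what later leaves C1'–OH as the only free hydroxyl (a 1,2-acetyl shift between O5' and O6' would be harmless).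

Step 9
Reactants: 19 (2R,3R,4E)-5-{(2S,3S)-3-[(2S)-6-oxo-3,6-dihydro-2H-pyran-2-yl]oxiran-2-yl}pent-4-ene-2,3-diyl diacetate; 20 trimethyl borate
Product: 22 (2R,3R,4E,6S,7S)-7-hydroxy-6-methoxy-7-[(2S)-6-oxo-3,6-dihydro-2H-pyran-2-yl]hept-4-ene-2,3-diyl diacetate, via dimethyl borate ester 21 (not isolated)
Conditions: Pd(PPh3)4 (5 mol%), B(OMe)3 (2 equiv), THF, 0 °C to rt; aq. NH4Cl
Reagents that add atoms: trimethyl borate, COB(OC)OC
Why: Zerovalent palladium ionises the vinyl oxirane with inversion and the borate formed at the C1' alkoxide hands methoxide to the adjacent allyl terminus C2' with a second inversion (borate-mediated Tsuji–Trost-type allylic substitution), giving net retention at C2' and hence the 1',2'-syn hydroxy methyl ether, while the much slower-ionising C5' allylic acetate is left alone under these neutral conditions.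

## Compound list

1 | (R)-2-acetoxypropanoyl chloride | C[C@@H](OC(C)=O)C(Cl)=O | starting material
2 | (trimethylsilyl)diazomethane | C[Si](C)(C)C=[N+]=[N-] | starting material
3 | (2R)-4-diazo-3-oxobutan-2-yl acetate | C[C@@H](OC(C)=O)C(=O)C=[N+]=[N-] | intermediate
4 | furan | c1ccoc1 | starting material
5 | (2R,4E,6Z)-3,8-dioxoocta-4,6-dien-2-yl acetate | O=C/C=C\C=C\C(=O)[C@@H](C)OC(C)=O | intermediate
6 | (2R,4E,6E)-3,8-dioxoocta-4,6-dien-2-yl acetate | O=C/C=C/C=C/C(=O)[C@@H](C)OC(C)=O | intermediate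
7 | allyltributylstannane | C=CC[Sn](CCCC)(CCCC)CCCC | starting material
8 | (2R,4E,6E,8S)-3-oxo-8-(tributylstannyloxy)undeca-4,6,10-trien-2-yl acetate | C=CC[C@H](O[Sn](CCCC)(CCCC)CCCC)/C=C/C=C/C(=O)[C@@H](C)OC(C)=O | intermediate
9 | (2R,4E,6E,8S)-8-hydroxy-3-oxoundeca-4,6,10-trien-2-yl acetate | C=CC[C@H](O)/C=C/C=C/C(=O)[C@@H](C)OC(C)=O | intermediate
10 | tert-butyl hydroperoxide | CC(C)(C)OO | starting material
11 | (2R,4E)-5-{(2S,3S)-3-[(1S)-1-hydroxybut-3-en-1-yl]oxiran-2-yl}-3-oxopent-4-en-2-yl acetate | O1[C@@H](/C=C/C(=O)[C@@H](C)OC(C)=O)[C@@H]1[C@@H](O)CC=C | intermediate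
12 | acryloyl chloride | C=CC(=O)Cl | starting material
13 | (1S)-1-{(2S,3S)-3-[(1E,4R)-4-acetoxy-3-oxopent-1-en-1-yl]oxiran-2-yl}but-3-en-1-yl prop-2-enoate | O1[C@@H](/C=C/C(=O)[C@@H](C)OC(C)=O)[C@@H]1[C@@H](OC(=O)C=C)CC=C | intermediate
14 | (2R,4E)-3-oxo-5-{(2S,3S)-3-[(2S)-6-oxo-3,6-dihydro-2H-pyran-2-yl]oxiran-2-yl}pent-4-en-2-yl acetate | O1[C@@H](/C=C/C(=O)[C@@H](C)OC(C)=O)[C@@H]1[C@@H]2CC=CC(=O)O2 | intermediate
15 | catecholborane | [H]B1Oc2ccccc2O1 | starting material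
16 | (2R,3R,4E)-3-(1,3,2-benzodioxaborol-2-yloxy)-5-{(2S,3S)-3-[(2S)-6-oxo-3,6-dihydro-2H-pyran-2-yl]oxiran-2-yl}pent-4-en-2-yl acetate | O1[C@@H](/C=C/[C@@H](OB3Oc4ccccc4O3)[C@@H](C)OC(C)=O)[C@@H]1[C@@H]2CC=CC(=O)O2 | intermediate
17 | (2R,3R,4E)-3-hydroxy-5-{(2S,3S)-3-[(2S)-6-oxo-3,6-dihydro-2H-pyran-2-yl]oxiran-2-yl}pent-4-en-2-yl acetate | O1[C@@H](/C=C/[C@@H](O)[C@@H](C)OC(C)=O)[C@@H]1[C@@H]2CC=CC(=O)O2 | intermediate
18 | acetic anhydride | CC(=O)OC(C)=O | starting material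
19 | (2R,3R,4E)-5-{(2S,3S)-3-[(2S)-6-oxo-3,6-dihydro-2H-pyran-2-yl]oxiran-2-yl}pent-4-ene-2,3-diyl diacetate | O1[C@@H](/C=C/[C@@H](OC(C)=O)[C@@H](C)OC(C)=O)[C@@H]1[C@@H]2CC=CC(=O)O2 | intermediate
20 | trimethyl borate | COB(OC)OC | starting material
21 | (2R,3R,4E,6S,7S)-7-[(dimethoxyboranyl)oxy]-6-methoxy-7-[(2S)-6-oxo-3,6-dihydro-2H-pyran-2-yl]hept-4-ene-2,3-diyl diacetate | CO[C@@H](/C=C/[C@@H](OC(C)=O)[C@@H](C)OC(C)=O)[C@@H](OB(OC)OC)[C@@H]1CC=CC(=O)O1 | intermediate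
22 | (2R,3R,4E,6S,7S)-7-hydroxy-6-methoxy-7-[(2S)-6-oxo-3,6-dihydro-2H-pyran-2-yl]hept-4-ene-2,3-diyl diacetate, i.e. (6S)-6-[(1S,2S,3E,5R,6R)-5,6-diacetoxy-1-hydroxy-2-methoxyhept-3-enyl]-5,6-dihydro-2H-pyran-2-one | CO[C@@H](/C=C/[C@@H](OC(C)=O)[C@@H](C)OC(C)=O)[C@@H](O)[C@@H]1CC=CC(=O)O1 | target

## Step count and weak points

Total steps: 9. Longest linear sequence: 9 (1 to 22); furan 4 enters at step 2.

Stereocentres: C6' comes from 1; C6 is set in step 3; C1' and C2' in step 4 (C2' is kept by double inversion in step 9); C5' in step 7.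

The three steps most likely to fail:

Step 2. The α'-acetoxy carbenoid may be diverted (attack by the acetate carbonyl, carbene dimerisation) and the doubly activated dienal is sensitive. The fallback sets out from 3 and comes back at 6, replacing the carbenoid ring-opening by a Wittig assembly from a furan-derived C4 dialdehyde. HBr (48% aq.) in Et2O at 0 °C converts 3 into (2R)-4-bromo-3-oxobutan-2-yl acetate F1. PPh3 in toluene gives [(3R)-3-acetoxy-2-oxobutyl]triphenylphosphonium bromide F2, and aqueous Na2CO3 turns this into the acyl-stabilised ylide (2R)-3-oxo-4-(triphenylphosphoranylidene)butan-2-yl acetate F3. Olefination of commercial (E)-4,4-dimethoxybut-2-enal (fumaraldehyde mono(dimethyl acetal), made industrially from furan by bromine/methanol dearomatisation) in CH2Cl2 gives (2R,4E,6E)-8,8-dimethoxy-3-oxoocta-4,6-dien-2-yl acetate F4. Amberlyst-15 in wet acetone then releases the aldehyde to give 6.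

Step 4. The C1'=C2' bond is the γ,δ-alkene of a dienone and may be too electron-poor for the titanium/tartrate oxidant. The fallback sets out from 6 and comes back at 11, epoxidising before the allylation through iminium activation instead of hydroxyl direction. (R)-2-[Bis(3,5-bis(trifluoromethyl)phenyl)(trimethylsilyloxy)methyl]pyrrolidine (10 mol%) with 35% aq. H2O2 in CH2Cl2 at rt gives (2R,3S)-3-[(1E,4R)-4-acetoxy-3-oxopent-1-en-1-yl]oxirane-2-carbaldehyde F5. The step 3 allylation conditions, now with the Felkin–Anh preference of the epoxy aldehyde matched to the (S)-BINOL catalyst, give (2R,4E)-3-oxo-5-{(2S,3R)-3-[(1S)-1-(tributylstannyloxy)but-3-en-1-yl]oxiran-2-yl}pent-4-en-2-yl acetate F6, which is hydrolysed on work-up to 11.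

Step 9. Zerovalent palladium could also ionise the C5' allylic acetate (scrambling or elimination), or methoxide could add at the distal allyl terminus. The fallback sets out from 14 and comes back at 22, moving the methoxylation to the enone stage, where no allylic acetate exists, at the cost of a silyl group.
- Pd(PPh3)4/B(OMe)3 in THF converts 14, through (2R,4E,6S,7S)-7-[(dimethoxyboranyl)oxy]-6-methoxy-3-oxo-7-[(2S)-6-oxo-3,6-dihydro-2H-pyran-2-yl]hept-4-en-2-yl acetate F7, into (2R,4E,6S,7S)-7-hydroxy-6-methoxy-3-oxo-7-[(2S)-6-oxo-3,6-dihydro-2H-pyran-2-yl]hept-4-en-2-yl acetate F8.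
- TESOTf/2,6-lutidine in CH2Cl2 at −78 °C gives (2R,4E,6S,7S)-6-methoxy-3-oxo-7-[(2S)-6-oxo-3,6-dihydro-2H-pyran-2-yl]-7-(triethylsilyloxy)hept-4-en-2-yl acetate F9.
- The step 7 reduction gives, through (2R,3R,4E,6S,7S)-3-(1,3,2-benzodioxaborol-2-yloxy)-6-methoxy-7-[(2S)-6-oxo-3,6-dihydro-2H-pyran-2-yl]-7-(triethylsilyloxy)hept-4-en-2-yl acetate F10, the alcohol (2R,3R,4E,6S,7S)-3-hydroxy-6-methoxy-7-[(2S)-6-oxo-3,6-dihydro-2H-pyran-2-yl]-7-(triethylsilyloxy)hept-4-en-2-yl acetate F11.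
- Ac2O/pyridine/DMAP gives (2R,3R,4E,6S,7S)-6-methoxy-7-[(2S)-6-oxo-3,6-dihydro-2H-pyran-2-yl]-7-(triethylsilyloxy)hept-4-ene-2,3-diyl diacetate F12.
- HF·pyridine in THF at 0 °C removes the silyl group to give 22.

Further compounds

F1 | step 2 | (2R)-4-bromo-3-oxobutan-2-yl acetate | C[C@@H](OC(C)=O)C(=O)CBr
F2 | step 2 | [(3R)-3-acetoxy-2-oxobutyl]triphenylphosphonium bromide | C[C@@H](OC(C)=O)C(=O)C[P+](c1ccccc1)(c1ccccc1)c1ccccc1.[Br-]
F3 | step 2 | (2R)-3-oxo-4-(triphenylphosphoranylidene)butan-2-yl acetate | C[C@@H](OC(C)=O)C(=O)C=P(c1ccccc1)(c1ccccc1)c1ccccc1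
F4 | step 2 | (2R,4E,6E)-8,8-dimethoxy-3-oxoocta-4,6-dien-2-yl acetate | COC(OC)/C=C/C=C/C(=O)[C@@H](C)OC(C)=O
F5 | step 4 | (2R,3S)-3-[(1E,4R)-4-acetoxy-3-oxopent-1-en-1-yl]oxirane-2-carbaldehyde | O1[C@@H](/C=C/C(=O)[C@@H](C)OC(C)=O)[C@@H]1C=O
F6 | step 4 | (2R,4E)-3-oxo-5-{(2S,3R)-3-[(1S)-1-(tributylstannyloxy)but-3-en-1-yl]oxiran-2-yl}pent-4-en-2-yl acetate | O1[C@@H](/C=C/C(=O)[C@@H](C)OC(C)=O)[C@@H]1[C@@H](O[Sn](CCCC)(CCCC)CCCC)CC=C
F7 | step 9 | (2R,4E,6S,7S)-7-[(dimethoxyboranyl)oxy]-6-methoxy-3-oxo-7-[(2S)-6-oxo-3,6-dihydro-2H-pyran-2-yl]hept-4-en-2-yl acetate | CO[C@@H](/C=C/C(=O)[C@@H](C)OC(C)=O)[C@@H](OB(OC)OC)[C@@H]1CC=CC(=O)O1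
F8 | step 9 | (2R,4E,6S,7S)-7-hydroxy-6-methoxy-3-oxo-7-[(2S)-6-oxo-3,6-dihydro-2H-pyran-2-yl]hept-4-en-2-yl acetate | CO[C@@H](/C=C/C(=O)[C@@H](C)OC(C)=O)[C@@H](O)[C@@H]1CC=CC(=O)O1
F9 | step 9 | (2R,4E,6S,7S)-6-methoxy-3-oxo-7-[(2S)-6-oxo-3,6-dihydro-2H-pyran-2-yl]-7-(triethylsilyloxy)hept-4-en-2-yl acetate | CO[C@@H](/C=C/C(=O)[C@@H](C)OC(C)=O)[C@@H](O[Si](CC)(CC)CC)[C@@H]1CC=CC(=O)O1
F10 | step 9 | (2R,3R,4E,6S,7S)-3-(1,3,2-benzodioxaborol-2-yloxy)-6-methoxy-7-[(2S)-6-oxo-3,6-dihydro-2H-pyran-2-yl]-7-(triethylsilyloxy)hept-4-en-2-yl acetate | CO[C@@H](/C=C/[C@@H](OB2Oc3ccccc3O2)[C@@H](C)OC(C)=O)[C@@H](O[Si](CC)(CC)CC)[C@@H]1CC=CC(=O)O1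
F11 | step 9 | (2R,3R,4E,6S,7S)-3-hydroxy-6-methoxy-7-[(2S)-6-oxo-3,6-dihydro-2H-pyran-2-yl]-7-(triethylsilyloxy)hept-4-en-2-yl acetate | CO[C@@H](/C=C/[C@@H](O)[C@@H](C)OC(C)=O)[C@@H](O[Si](CC)(CC)CC)[C@@H]1CC=CC(=O)O1
F12 | step 9 | (2R,3R,4E,6S,7S)-6-methoxy-7-[(2S)-6-oxo-3,6-dihydro-2H-pyran-2-yl]-7-(triethylsilyloxy)hept-4-ene-2,3-diyl diacetate | CO[C@@H](/C=C/[C@@H](OC(C)=O)[C@@H](C)OC(C)=O)[C@@H](O[Si](CC)(CC)CC)[C@@H]1CC=CC(=O)O1
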